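**Bench rule.** Tuesday's flask and Wednesday's differ in c(L), yet at 1.25 d their Z readings lie close: 13.8% on Tuesday, 13.5% on Wednesday. The bench rule treats E as staying near its charge (pseudo-first-order), so percent curves copy each other and Wednesday's flask should repeat Tuesday's Z of 50.2% at 15.0 d.

| setting | Wednesday's | Tuesday's | flask |
|---|---|---|---|
| L | 0.050 M | 0.034 M | 0.050 M |
| E | 0.050 M | 0.050 M | 0.0500 M |
| remark | the very flask that is asked about, followed so far | run made earlier |  |
| time |  |  | 15 d |

| run | time / d | X / % | Z / % |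
|---|---|---|---|
| Wednesday's | 0.417 | 10.8 | 3.4 |
| Wednesday's | 0.833 | 23.5 | 8.3 |
| Wednesday's | 1.25 | 33.2 | 13.5 |
| Wednesday's | 1.67 | 37.1 | 16.9 |
| Wednesday's | 2.50 | 40.0 | 21.6 |
| Tuesday's | 1.25 | 31.9 | 13.8 |
| Tuesday's | 2.08 | 39.7 | 20.2 |
| Tuesday's | 3.00 | 38.6 | 24.0 |
| Tuesday's | 5.00 | 35.1 | 30.8 |
| Tuesday's | 10.0 | 27.0 | 41.8 |
| Tuesday's | 15.0 | 21.0 | 50.2 |

(each reading ± 0.5 percentage points)



- amount of X in the flask at 15 d, in percent of the L charged
- amount of Z in the flask at 15 d, in percent of the L charged
- amount of G in the flask at 15 d, in percent of the L charged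

**Its border.** This text's own reckoning assumes one E used per Z. The share of E used is then Z times c(L)/c(E), a ratio of 0.680 on Tuesday and 1.00 on Wednesday. By its last reading Tuesday's flask has thus used about 34.1% of its E, so E was not holding at its charge there, and a copy in Wednesday's flask would use 50.2%.

**E exposure.** Suppose Z forms in proportion to c(E) and to a percent course shared by both flasks. The shared quantity is then the E exposure, the natural logarithm of one over the share of E left, divided by the ratio. Tuesday's last reading gives 0.614. Run backwards at Wednesday's ratio, it gives Z 45.9%, less than Tuesday's reading.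

**The forecast.** It gives X 21.4%, Z 49.8% and G 28.8%, holding that “Wednesday at 15 d should therefore nearly copy Tuesday”. On Z it stands above this reckoning.

**The flask.** It gives X 22.6%, Z 46.9% and G 6.48%.

    G ⇌ J (K = 3.10, k = 9.00 × 10⁻⁵ min⁻¹)
    G ⇌ X (K = 3.00, k = 8.10 × 10⁻⁴ min⁻¹)
    G + E → Z (k = 0.00500 M⁻¹ min⁻¹)
    L → G (k = 0.00120 min⁻¹)
    X ⇌ D (K = 0.370, k = 3.60 × 10⁻⁴ min⁻¹)

**Not at rest.** Wednesday's computed Z corresponds to an exposure of 0.632, a little above the one read from Tuesday's flask. L stands at 0% at 15.0 d, but Wednesday's flask is still moving: at 150 d, Z reaches 86.2%, X falls to 4.79%, G to 1.57%, and E, in percent of its own charge, from 53.1% to 13.8%. The exposure by then is 1.98.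

**Neighbour flask.** With 0.12 M of L the ratio is 2.40, and Tuesday's exposure gives Z 32.1%. The neighbour's computed Z is 34.2%, with 18% of its E left.

The numbers in the tables are calculated for an exercise, and the scatter is random.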